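## Structural features

The target 26 is a eudesmane: ring A (C1–C5, C10) and ring B (C5–C10) share the C5–C10 bond, a tetrasubstituted C4=C5 alkene sits at the fusion, and the quaternary C10 carries the angular methyl C14. Ring A holds the allylic isobutyrate at C3 (S, β) next to methyl-bearing C4. Ring B holds the adjacent pair C7 (R, methyl acrylate C11(=C13H2)–C12) and C8 (R, acetate), cis to each other and on the same β face as C14, so C8 and C10 stand 1,3 across C9. The fragile parts are the α-methylene ester (a Michael acceptor whose alkene can slip to C7=C11 under base), the ionisable allylic ester at C3, three ester groups that must stay distinct, and the cis O8/C12 pair, which closes to a γ-lactone whenever O8 is free. The real difficulty is the quaternary C10 in a fixed relation to the remote C7/C8 pair, together with the order in which the acrylate and the two acyloxy groups are unveiled. The key step uses the atom row C6–C5–C4–C3: C5 belongs to both rings and is bonded to C4, whose only other substituent is the methyl C15, so C5≡C4–C15 can ride on C10 as a propynyl group and pass a metal carbene from C6 (ring B) to C3 (ring A). A descriptor check shows that the acyclic substrate 14 (3S,4R,6R) and the diene 15 (C7 S, C8 R, C10 R) map onto 26 with no change of spatial arrangement (the letter at C7 changes only through ligand priority). In the open chain the C7 arm and O8 are anti, so the allylboron reagent must be the E isomer; the Z isomer that a catalysed 1,4-hydroboration of a pentadienoate would supply leads to the C8 epimer.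

## Logic of the disconnections

26 ⇒ 25 ⇒ 24. The O8–acetyl bond is cut first and O8 is then masked as a silyl ether. The acetate cannot survive enolate chemistry, and a free O8 next to the C12 ester invites lactonisation, so the acetate must go on last. This removes one of three esters from every earlier intermediate. The forward steps must expose O8 only under buffered acid, never as an alkoxide, and acylate it at once.

24 ⇒ 23. The O3–isobutyryl bond is cut. The isobutyrate has an acidic α-hydrogen and must therefore follow the enolate step. In 23 only O3 is free, so no site selectivity is needed; the acylation base must be too weak to move the acrylate alkene.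

23 ⇒ 20. The C11=C13 bond is cut and C13 removed. An acrylate would not survive hydroboration, amidine base or hydride. This leaves a plain acetic ester arm. The forward step needs the ester enolate beside a free O3–H (a dianion) and a weak base for the final elimination.

20 ⇒ 19. The C3–H bond is cut (carbinol to ketone). The C3 configuration then comes from hydride attack on the face opposite C14. The reduction must be strictly 1,2.

19 ⇒ 15 (through 17). The C3–O bond is cut and the alkene moved from C4=C5 back to C5=C6, restoring C3=C4. The heteroannular diene is what the metathesis delivers. Ring A then carries no oxygen. The borane must choose the C3 terminus over C6.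

15 ⇒ 14. The C3=C4 and C5=C6 bonds are cut. Both rings vanish and all three stereocentres can be made on an open chain. The forward step needs ruthenium to start at C6 only and the hindered C4 carbene to close onto a trisubstituted alkene.

14 ⇒ 8 + 11 (through 13). The O8–Si bond and then the C7–C8 bond are cut. One allyl transfer sets both adjacent centres; the E geometry of 11 gives the anti pair. C10 is too remote to help, so the catalyst must decide the face, and O8 must be silylated before it can lactonise. A lactone tether between O8 and C12 was considered as the spectator and rejected, because it could not be reopened cleanly once the methylene group is in place.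

11 ⇒ 9 + 10. The alkene of 11 is cut by cross-metathesis logic into two commercial terminal alkenes. The forward step must favour the E isomer.

8 ⇒ 6. The C8–C9 bond is cut (one carbon). The epoxide route delivers C9 as a formyl group directly on C10. The forward step is an olefination of a hindered α-quaternary aldehyde followed by mild hydrolysis.

6 ⇒ 5 ⇒ 2 + 3. C1 of the terpene chain is restored (glycol), then the C10–C5 bond is cut. The quaternary centre then arises by stereospecific opening of a trisubstituted epoxide. The nucleophile must attack the tertiary carbon with inversion.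

2 ⇒ 1. The two epoxide C–O bonds are cut. The forward step is a hydroxyl-directed asymmetric epoxidation that ignores the remote alkene.

## Other disconnections considered

Alternative 1: The cut is C7–C8 in ring B. In the forward direction the allylic bromide A2, a ring A cyclohexene carrying the C3 isobutyrate, the C10 acetaldehyde arm and a 2-(bromomethyl)but-2-enoate chain on C5, would be treated with CrCl2 (divalent chromium). The allylchromium species adds through C7 to the C8 aldehyde and gives A1, the 8-deacetyl compound, which is identical with 25. In its favour, the acrylate, the C8 carbinol and ring B all appear in one step at the very end, and A1 is one acetylation from 26. On step economy after the key step this is clearly better than the chosen plan, which needs seven further steps. It also avoids both the hydroboration of a diene and the late enolate methylenation, and the chromium reagent tolerates esters at least as well as the ruthenium carbene. Against it, A2 already contains C3 and the quaternary C10 next to a tetrasubstituted alkene and is not short to make. The cis relation of C7 and C8 is what such closures usually give, but whether the pair forms on the face of C14 depends on the conformational bias of ring A alone. The chromium alkoxide sits cis to the ester and may lactonise, after which the methylene lactone cannot be reopened cleanly. Mechanistically both plans close ring B; the alternative creates two stereocentres under substrate control where the chosen plan creates none in its key step and sets all of them earlier under reagent control or by stereospecific substitution. Overall length should be similar, with the risk in the alternative concentrated in one late diastereoselective step.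

Alternative 2: The cuts are C5–C6 and C9–C10. The quinone A4 (2-methoxy-5-methyl-1,4-benzoquinone) and the diene A5 (2-silyloxybutadiene) would combine endo under a chiral Lewis acid such as TiCl2(BINOLate) (tetravalent titanium) to give the cis-fused adduct A3. In its favour, ring B and the quaternary C10 with its methyl group arise in one catalytic enantioselective step from two very simple partners. The regiochemistry is predictable, because the C1 carbonyl is a vinylogous ester and the C4 carbonyl therefore activates C10 as the β-carbon. The C8 oxygen is already present as an enol ether. On the speed of reaching a bicyclic core and on setting C10 catalytically it is better than the chosen plan. Against it, A3 has the wrong pattern almost everywhere else. The C1 carbonyl must be removed, the C4 carbonyl turned into the methyl-bearing alkene, and the C3 enol ether reduced to the β-carbinol. The three-carbon acrylate unit must be attached at C7 with control of C7 and C8, and three carbonyl-type groups must be told apart throughout. Mechanistically it is a concerted [4+2] that makes two stereocentres, one of which is later erased, against a carbene relay that makes none. On step economy its simplicity comes early and the endgame should be considerably longer than the nine functional-group steps the chosen plan needs in total after ring formation.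

Alternative 3: The cuts are C3–C4 and C5–C10. The acyclic dienyne A7 would undergo an intramolecular [4+2] of the C4≡C5 alkyne with the C10=C1–C2=C3 diene, thermally or with Ni(cod)2 (zerovalent nickel) and a triaryl phosphite, to give the 1,4-diene A6. In its favour, it also closes both rings from an open chain with the same spectator groups. It places the C4=C5 alkene exactly where 26 has it, which is better than the chosen plan, where the alkene must be moved. A7 also has no quaternary centre and is simpler to make than 14. Against it, C10 is created in the key step under the influence of C7 and C8 through the tether only, so the face is uncertain. The diene terminus is 1,1-disubstituted and the alkyne unactivated, so the thermal reaction should be sluggish. After the cycloaddition the doubly allylic C3 must be oxidised and C1=C2 then saturated selectively before the same reduction and acylation steps follow. Mechanistically a nickelacycle pathway replaces the carbene relay. Structurally the chosen plan fixes C10 before ring formation by a stereospecific substitution, whereas the alternative leaves it to substrate control. On step economy the two are about equal.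

Key step: step 8

Remarks on the chemistry:
- L-(+)-diethyl tartrate is taken as the ligand that converts geraniol into the (2S,3S)-epoxide.
- (S)-TRIP is (S)-3,3′-bis(2,4,6-triisopropylphenyl)-1,1′-binaphthyl-2,2′-diyl hydrogen phosphate; it is chosen on the assumption that the (R)-acid steers allyl transfer to the Re face of an aldehyde, and the (R)-acid would be used if the sense proved opposite.
- Atom labels C1–C15 follow eudesmane numbering throughout.

## Route

Step 1
Reactants: 1 geraniol
Product: 2 (2S,3S)-2,3-epoxygeraniol
Conditions: Ti(OiPr)4 (5 mol%), L-(+)-diethyl tartrate (6 mol%), t-BuOOH, 4 Å MS, CH2Cl2, −20 °C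
Reagents that add atoms: tert-butyl hydroperoxide, CC(C)(C)OO
Why: Sharpless asymmetric epoxidation; the allylic hydroxyl binds titanium, so only C2=C3 of the terpene chain is oxidised and the tartrate sets both epoxide carbons, the tertiary one being the future C10.

Step 2
Reactants: 2 (2S,3S)-2,3-epoxygeraniol; 3 propyne
Product: 5 (2R,3S)-3,7-dimethyl-3-(prop-1-ynyl)oct-6-ene-1,2-diol, via diethyl(prop-1-ynyl)aluminium 4 (not isolated)
Conditions: 3, n-BuLi, toluene, −78 → 0 °C; Et2AlCl, 0 °C; then 2, 0 °C → rt; aq. KNaC4H4O6
Reagents that add atoms: none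
Why: Hydroxyl-directed opening of a 2,3-epoxy alcohol by an alkynylalane; the aluminium alkoxide holds the reagent at O1 and the activated epoxide is attacked at the tertiary carbon, which carries the larger positive charge, with inversion, so the quaternary C10 is set stereospecifically.

Step 3
Reactants: 5 (2R,3S)-3,7-dimethyl-3-(prop-1-ynyl)oct-6-ene-1,2-diol
Product: 6 (2S)-2,6-dimethyl-2-(prop-1-ynyl)hept-5-enal
Conditions: NaIO4, THF/H2O, 0 °C → rt
Reagents that add atoms: none
Why: Periodate glycol cleavage removes the terminal carbinol carbon as formaldehyde; the α-quaternary aldehyde cannot epimerise and alkyne and alkene are inert.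

Step 4
Reactants: 6 (2S)-2,6-dimethyl-2-(prop-1-ynyl)hept-5-enal
Product: 8 (3R)-3,7-dimethyl-3-(prop-1-ynyl)oct-6-enal, via methyl enol ether 7 (not isolated)
Conditions: Ph3P(CH2OMe)Cl, KN(SiMe3)2, THF, 0 °C; 6, 0 °C → rt; then 2 M aq. HCl, THF, rt
Reagents that add atoms: (methoxymethyl)triphenylphosphonium chloride, COC[P+](c1ccccc1)(c1ccccc1)c1ccccc1.[Cl-]; water, O
Why: Wittig methoxymethylenation followed by enol ether hydrolysis, a one-carbon homologation that installs C8 as the aldehyde; dilute acid at room temperature leaves the trisubstituted alkene and the alkyne alone.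

Step 5
Reactants: 9 methyl but-3-enoate; 10 2-allyl-4,4,5,5-tetramethyl-1,3,2-dioxaborolane
Product: 11 methyl (3E)-5-(4,4,5,5-tetramethyl-1,3,2-dioxaborolan-2-yl)pent-3-enoate
Conditions: second-generation Hoveyda–Grubbs catalyst RuCl2(H2IMes)(=CH-C6H4-2-OiPr) (2 mol%), 9 (3 equiv), CH2Cl2, 40 °C
Reagents that add atoms: none
Why: Olefin cross-metathesis of two terminal alkenes with loss of ethene; secondary metathesis should enrich the more stable E isomer, which is the geometry the next step requires.

Step 6
Reactants: 8 (3R)-3,7-dimethyl-3-(prop-1-ynyl)oct-6-enal; 11 methyl (3E)-5-(4,4,5,5-tetramethyl-1,3,2-dioxaborolan-2-yl)pent-3-enoate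
Product: 13 methyl (3S,4R,6R)-3-ethenyl-4-hydroxy-6,10-dimethyl-6-(prop-1-ynyl)undec-9-enoate, via pinacol borate 12 (not isolated)
Conditions: (S)-TRIP (5 mol%), 11 (2 equiv), 4 Å MS, toluene, −30 → 0 °C; aq. NaHCO3 work-up; used at once
Reagents that add atoms: none
Why: Chiral phosphoric acid-catalysed allylboration through a closed six-membered chair transition state; the E alkene places the CH2CO2Me group equatorial and so gives the anti C7/C8 pair, and the acid directs the allyl group to the Si face of the aldehyde (C8 R) because the remote C10 exerts little bias. The E isomer is also the faster-reacting one in chair-type transfer, so an excess of E-enriched 11 limits the contribution of its Z isomer.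

Step 7
Reactants: 13 methyl (3S,4R,6R)-3-ethenyl-4-hydroxy-6,10-dimethyl-6-(prop-1-ynyl)undec-9-enoate
Product: 14 methyl (3S,4R,6R)-4-(tert-butyldimethylsilyloxy)-3-ethenyl-6,10-dimethyl-6-(prop-1-ynyl)undec-9-enoate
Conditions: TBSOTf, 2,6-lutidine, CH2Cl2, −78 °C
Reagents that add atoms: tert-butyldimethylsilyl trifluoromethanesulfonate, CC(C)(C)[Si](C)(C)OS(=O)(=O)C(F)(F)F
Why: Silyl ether formation with a silyl triflate and a hindered base is fast at low temperature and should outrun lactonisation of the γ-hydroxy ester; no stereocentre is touched.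

Step 8
Reactants: 14 methyl (3S,4R,6R)-4-(tert-butyldimethylsilyloxy)-3-ethenyl-6,10-dimethyl-6-(prop-1-ynyl)undec-9-enoate
Product: 15 methyl 2-[(2S,3R,4aR)-3-(tert-butyldimethylsilyloxy)-4a,8-dimethyl-2,3,4,4a,5,6-hexahydronaphthalen-2-yl]acetate (8β-silyloxy eudesma-3,5-diene with the C7 acetic ester arm)
Conditions: second-generation Grubbs catalyst RuCl2(H2IMes)(PCy3)(=CHPh) (10 mol%, two portions), toluene (3 mM), 80 °C, argon sparge
Reagents that add atoms: none
Why: This is a tandem ring-closing enyne and olefin metathesis of an acyclic dienyne, a known way to turn such chains into fused bicyclic 1,3-dienes. The catalyst loads at the only monosubstituted alkene, the vinyl group on C7, to give a C6 alkylidene; [2+2] addition to the alkyne through C5 and cycloreversion form C5=C6 and leave a vinylcarbene on C4. Ring B is thereby closed in the exo mode as a six-membered ring, with only C5 of the alkyne inside the ring. Ring A closes as a six-membered ring by olefin metathesis of the C4 alkylidene with the C3=CMe2 alkene, forming C3=C4 and releasing Ru=CMe2, which re-enters on the vinyl group of the next molecule and sheds isobutene. No stereocentre is formed, and C7, C8 and C10 are spectators that cannot epimerise under these neutral conditions. The step needs selectivity in the site of initiation, which the substitution pattern secures: the trisubstituted alkene and the methyl-capped alkyne flanked by quaternary C10 do not load ruthenium. It also needs exo over endo closure (six- against seven-membered) and ring closure of the hindered C4 carbene in preference to intermolecular transfer, which the gem-disubstituted C10, high dilution and heat are meant to secure. Loss of volatile isobutene and formation of the conjugated diene drive the sequence forward.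

Step 9
Reactants: 15 methyl 2-[(2S,3R,4aR)-3-(tert-butyldimethylsilyloxy)-4a,8-dimethyl-2,3,4,4a,5,6-hexahydronaphthalen-2-yl]acetate
Product: 17 methyl 2-[(2S,3R,4aR,7R,8R)-3-(tert-butyldimethylsilyloxy)-7-hydroxy-4a,8-dimethyl-2,3,4,4a,5,6,7,8-octahydronaphthalen-2-yl]acetate (3α-hydroxy, 4α-H expected), via alkylborane 16 (not isolated)
Conditions: 9-BBN-H dimer, THF, 0 → 60 °C; then 30% H2O2, 3 M aq. NaOAc, 0 °C → rt
Reagents that add atoms: hydrogen peroxide, OO
Why: Hydroboration–oxidation; the bulky borane should add boron to C3, the less substituted and far more open terminus of the diene (C6 is flanked by substituted C7), from the face opposite C14, and it leaves ester and silyl ether alone. The new centres at C3 and C4 are both erased in step 10, so their configuration does not matter.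

Step 10
Reactants: 17 methyl 2-[(2S,3R,4aR,7R,8R)-3-(tert-butyldimethylsilyloxy)-7-hydroxy-4a,8-dimethyl-2,3,4,4a,5,6,7,8-octahydronaphthalen-2-yl]acetate
Product: 19 methyl 2-[(2R,3R,4aR)-3-(tert-butyldimethylsilyloxy)-4a,8-dimethyl-7-oxo-1,2,3,4,4a,5,6,7-octahydronaphthalen-2-yl]acetate, via deconjugated ketone 18 (not isolated)
Conditions: Dess–Martin periodinane, CH2Cl2, 0 °C → rt; then DBU (3 equiv), rt
Reagents that add atoms: none
Why: Alcohol oxidation followed by base-mediated conjugation; deprotonation at C4 and reprotonation at C6 move the alkene into the tetrasubstituted, conjugated C4=C5 position, and C7 is not acidic, so its configuration is safe.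

Step 11
Reactants: 19 methyl 2-[(2R,3R,4aR)-3-(tert-butyldimethylsilyloxy)-4a,8-dimethyl-7-oxo-1,2,3,4,4a,5,6,7-octahydronaphthalen-2-yl]acetate
Product: 20 methyl 2-[(2R,3R,4aR,7S)-3-(tert-butyldimethylsilyloxy)-7-hydroxy-4a,8-dimethyl-1,2,3,4,4a,5,6,7-octahydronaphthalen-2-yl]acetate
Conditions: NaBH4, CeCl3·7H2O, MeOH, −78 → −40 °C
Reagents that add atoms: none
Why: Luche 1,2-reduction; hydride should enter axially on the α face, away from the axial C14 methyl, to give the equatorial 3β-alcohol (C3 S), and the ester is not reduced.

Step 12
Reactants: 20 methyl 2-[(2R,3R,4aR,7S)-3-(tert-butyldimethylsilyloxy)-7-hydroxy-4a,8-dimethyl-1,2,3,4,4a,5,6,7-octahydronaphthalen-2-yl]acetate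
Product: 23 methyl 2-[(2R,3R,4aR,7S)-3-(tert-butyldimethylsilyloxy)-7-hydroxy-4a,8-dimethyl-1,2,3,4,4a,5,6,7-octahydronaphthalen-2-yl]prop-2-enoate, via Mannich base 21 (not isolated), via ammonium iodide 22 (not isolated)
Conditions: LiN(iPr)2 (2.5 equiv), THF, −78 °C; CH2=NMe2+ I− (3 equiv), −78 °C → rt; aq. work-up; MeI, MeOH, rt; then aq. NaHCO3, CH2Cl2, rt
Reagents that add atoms: N,N-dimethylmethyleneiminium iodide (Eschenmoser's salt), C=[N+](C)C.[I-]
Why: Mannich α-methylenation of the ester through its alkoxide–enolate dianion, then quaternisation and elimination; the ester α-carbon is the only carbon nucleophile, any O-aminomethyl adduct is lost on work-up, and bicarbonate is too weak to move the new alkene to C7=C11. The transient C11 centre is destroyed in the elimination.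

Step 13
Reactants: 23 methyl 2-[(2R,3R,4aR,7S)-3-(tert-butyldimethylsilyloxy)-7-hydroxy-4a,8-dimethyl-1,2,3,4,4a,5,6,7-octahydronaphthalen-2-yl]prop-2-enoate
Product: 24 methyl 2-[(2R,3R,4aR,7S)-3-(tert-butyldimethylsilyloxy)-4a,8-dimethyl-7-(2-methylpropanoyloxy)-1,2,3,4,4a,5,6,7-octahydronaphthalen-2-yl]prop-2-enoate
Conditions: (i-PrCO)2O, Et3N, DMAP (cat.), CH2Cl2, 0 °C → rt
Reagents that add atoms: 2-methylpropanoic anhydride, CC(C)C(=O)OC(=O)C(C)C
Why: DMAP-catalysed acylation of the only free hydroxyl with retention at C3; the amine base is too weak to isomerise the acrylate.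

Step 14
Reactants: 24 methyl 2-[(2R,3R,4aR,7S)-3-(tert-butyldimethylsilyloxy)-4a,8-dimethyl-7-(2-methylpropanoyloxy)-1,2,3,4,4a,5,6,7-octahydronaphthalen-2-yl]prop-2-enoate
Product: 25 methyl 2-[(2R,3R,4aR,7S)-3-hydroxy-4a,8-dimethyl-7-(2-methylpropanoyloxy)-1,2,3,4,4a,5,6,7-octahydronaphthalen-2-yl]prop-2-enoate
Conditions: HF·pyridine, pyridine, THF, 0 °C → rt; crude product used at once
Reagents that add atoms: none
Why: Fluoride-mediated desilylation under buffered acidic conditions never forms an alkoxide at O8, which limits attack on the cis C12 ester (lactonisation) and spares the allylic isobutyrate.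

Step 15
Reactants: 25 methyl 2-[(2R,3R,4aR,7S)-3-hydroxy-4a,8-dimethyl-7-(2-methylpropanoyloxy)-1,2,3,4,4a,5,6,7-octahydronaphthalen-2-yl]prop-2-enoate
Product: 26 methyl 2-[(2R,3R,4aR,7S)-3-acetoxy-4a,8-dimethyl-7-(2-methylpropanoyloxy)-1,2,3,4,4a,5,6,7-octahydronaphthalen-2-yl]prop-2-enoate (CNP0127901.1)
Conditions: Ac2O, Et3N, DMAP (cat.), CH2Cl2, 0 °C → rt
Reagents that add atoms: acetic anhydride, CC(=O)OC(C)=O
Why: DMAP-catalysed acetylation of the hindered axial 8β-hydroxyl with retention; acylation removes the nucleophile that could otherwise close the lactone.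

## Compound list

1 | geraniol, (2E)-3,7-dimethylocta-2,6-dien-1-ol | CC(C)=CCC/C(C)=C/CO | starting material
2 | [(2S,3S)-3-methyl-3-(4-methylpent-3-enyl)oxiran-2-yl]methanol | OC[C@@H]1O[C@@]1(C)CCC=C(C)C | intermediate
3 | propyne | CC#C | starting material
4 | diethyl(prop-1-ynyl)aluminium | CC[Al](CC)C#CC | intermediate (not isolated)
5 | (2R,3S)-3,7-dimethyl-3-(prop-1-ynyl)oct-6-ene-1,2-diol | OC[C@H](O)[C@](C)(C#CC)CCC=C(C)C | intermediate
6 | (2S)-2,6-dimethyl-2-(prop-1-ynyl)hept-5-enal | O=C[C@](C)(C#CC)CCC=C(C)C | intermediate
7 | (3R)-1-methoxy-3,7-dimethyl-3-(prop-1-ynyl)octa-1,6-diene (E/Z mixture at C1=C2) | COC=C[C@](C)(C#CC)CCC=C(C)C | intermediate (not isolated)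
8 | (3R)-3,7-dimethyl-3-(prop-1-ynyl)oct-6-enal | O=CC[C@](C)(C#CC)CCC=C(C)C | intermediate
9 | methyl but-3-enoate | C=CCC(=O)OC | starting material
10 | 2-allyl-4,4,5,5-tetramethyl-1,3,2-dioxaborolane | C=CCB1OC(C)(C)C(C)(C)O1 | starting material
11 | methyl (3E)-5-(4,4,5,5-tetramethyl-1,3,2-dioxaborolan-2-yl)pent-3-enoate | COC(=O)C/C=C/CB1OC(C)(C)C(C)(C)O1 | intermediate
12 | methyl (3S,4R,6R)-3-ethenyl-6,10-dimethyl-6-(prop-1-ynyl)-4-[(4,4,5,5-tetramethyl-1,3,2-dioxaborolan-2-yl)oxy]undec-9-enoate | C=C[C@H](CC(=O)OC)[C@H](OB1OC(C)(C)C(C)(C)O1)C[C@](C)(C#CC)CCC=C(C)C | intermediate (not isolated)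
13 | methyl (3S,4R,6R)-3-ethenyl-4-hydroxy-6,10-dimethyl-6-(prop-1-ynyl)undec-9-enoate | C=C[C@H](CC(=O)OC)[C@H](O)C[C@](C)(C#CC)CCC=C(C)C | intermediate
14 | methyl (3S,4R,6R)-4-(tert-butyldimethylsilyloxy)-3-ethenyl-6,10-dimethyl-6-(prop-1-ynyl)undec-9-enoate | C=C[C@H](CC(=O)OC)[C@H](O[Si](C)(C)C(C)(C)C)C[C@](C)(C#CC)CCC=C(C)C | intermediate
15 | methyl 2-[(2S,3R,4aR)-3-(tert-butyldimethylsilyloxy)-4a,8-dimethyl-2,3,4,4a,5,6-hexahydronaphthalen-2-yl]acetate | COC(=O)C[C@H]1C=C2C(C)=CCC[C@]2(C)C[C@H]1O[Si](C)(C)C(C)(C)C | intermediate
16 | 3α-(9-borabicyclo[3.3.1]nonan-9-yl) adduct of 15 (boron on C3, hydrogen on C4, both α) | COC(=O)C[C@H]1C=C2[C@@H](C)[C@H](B3C4CCCC3CCC4)CC[C@]2(C)C[C@H]1O[Si](C)(C)C(C)(C)C | intermediate (not isolated)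
17 | methyl 2-[(2S,3R,4aR,7R,8R)-3-(tert-butyldimethylsilyloxy)-7-hydroxy-4a,8-dimethyl-2,3,4,4a,5,6,7,8-octahydronaphthalen-2-yl]acetate (expected major isomer) | COC(=O)C[C@H]1C=C2[C@@H](C)[C@H](O)CC[C@]2(C)C[C@H]1O[Si](C)(C)C(C)(C)C | intermediate
18 | methyl 2-[(2S,3R,4aR,8R)-3-(tert-butyldimethylsilyloxy)-4a,8-dimethyl-7-oxo-2,3,4,4a,5,6,7,8-octahydronaphthalen-2-yl]acetate | COC(=O)C[C@H]1C=C2[C@@H](C)C(=O)CC[C@]2(C)C[C@H]1O[Si](C)(C)C(C)(C)C | intermediate (not isolated)
19 | methyl 2-[(2R,3R,4aR)-3-(tert-butyldimethylsilyloxy)-4a,8-dimethyl-7-oxo-1,2,3,4,4a,5,6,7-octahydronaphthalen-2-yl]acetate | COC(=O)C[C@H]1CC2=C(C)C(=O)CC[C@]2(C)C[C@H]1O[Si](C)(C)C(C)(C)C | intermediate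
20 | methyl 2-[(2R,3R,4aR,7S)-3-(tert-butyldimethylsilyloxy)-7-hydroxy-4a,8-dimethyl-1,2,3,4,4a,5,6,7-octahydronaphthalen-2-yl]acetate | COC(=O)C[C@H]1CC2=C(C)[C@@H](O)CC[C@]2(C)C[C@H]1O[Si](C)(C)C(C)(C)C | intermediate
21 | methyl 3-(dimethylamino)-2-[(2R,3R,4aR,7S)-3-(tert-butyldimethylsilyloxy)-7-hydroxy-4a,8-dimethyl-1,2,3,4,4a,5,6,7-octahydronaphthalen-2-yl]propanoate (both C11 epimers) | COC(=O)C(CN(C)C)[C@H]1CC2=C(C)[C@@H](O)CC[C@]2(C)C[C@H]1O[Si](C)(C)C(C)(C)C | intermediate (not isolated)
22 | trimethylammonium iodide derived from 21 (both C11 epimers) | COC(=O)C(C[N+](C)(C)C)[C@H]1CC2=C(C)[C@@H](O)CC[C@]2(C)C[C@H]1O[Si](C)(C)C(C)(C)C.[I-] | intermediate (not isolated)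
23 | methyl 2-[(2R,3R,4aR,7S)-3-(tert-butyldimethylsilyloxy)-7-hydroxy-4a,8-dimethyl-1,2,3,4,4a,5,6,7-octahydronaphthalen-2-yl]prop-2-enoate | C=C(C(=O)OC)[C@H]1CC2=C(C)[C@@H](O)CC[C@]2(C)C[C@H]1O[Si](C)(C)C(C)(C)C | intermediate
24 | methyl 2-[(2R,3R,4aR,7S)-3-(tert-butyldimethylsilyloxy)-4a,8-dimethyl-7-(2-methylpropanoyloxy)-1,2,3,4,4a,5,6,7-octahydronaphthalen-2-yl]prop-2-enoate | C=C(C(=O)OC)[C@H]1CC2=C(C)[C@@H](OC(=O)C(C)C)CC[C@]2(C)C[C@H]1O[Si](C)(C)C(C)(C)C | intermediate
25 | methyl 2-[(2R,3R,4aR,7S)-3-hydroxy-4a,8-dimethyl-7-(2-methylpropanoyloxy)-1,2,3,4,4a,5,6,7-octahydronaphthalen-2-yl]prop-2-enoate | C=C(C(=O)OC)[C@H]1CC2=C(C)[C@@H](OC(=O)C(C)C)CC[C@]2(C)C[C@H]1O | intermediate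
26 | methyl 2-[(2R,3R,4aR,7S)-3-acetoxy-4a,8-dimethyl-7-(2-methylpropanoyloxy)-1,2,3,4,4a,5,6,7-octahydronaphthalen-2-yl]prop-2-enoate (methyl 8β-acetoxy-3β-isobutyryloxyeudesma-4,11(13)-dien-12-oate) | C=C(C(=O)OC)[C@H]1CC2=C(C)[C@@H](OC(=O)C(C)C)CC[C@]2(C)C[C@H]1OC(C)=O | target

## Step count and least certain steps

Total: 15 steps. Longest linear sequence: 14 steps (geraniol to 26 through steps 1–4 and 6–15; step 5 is a one-step branch).

Key step (step 8). The most likely failure is a stall after the first ring closure. The congested, disubstituted vinylcarbene on C4 may fail to engage the trisubstituted alkene and instead be intercepted by intermolecular methylene transfer, which would leave ring A open. Slow initiation through chelation of the ester carbonyl to ruthenium at C6 is a second hazard. The fallback separates the two closures and changes the metal for the second. From 14, the enyne closure alone would be run with the second-generation Grubbs catalyst RuCl2(H2IMes)(PCy3)(=CHPh) under an ethene atmosphere in CH2Cl2 at room temperature, giving the monocyclic isopropenyl diene F1, an isomer of 14 in which ring B is closed and C4 carries a methylene group. Ring A would then be closed in a second operation with the molybdenum alkylidene Mo(=CHCMe2Ph)(=N-2,6-iPr2C6H3)[OCMe(CF3)2]2 in benzene at 25–60 °C. This catalyst accepts 1,1-disubstituted and trisubstituted alkenes and tolerates the ester and silyl ether; it should expel isobutene and rejoin the route at 15.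

Step 6. Facial control by the acid may be weak on a branched aliphatic aldehyde, the Z component of 11 would feed the syn diastereomer, and the product may lactonise during work-up. The fallback replaces allyl transfer by an auxiliary-controlled aldol and a chain extension. From 8, the dibutylboron dienolate of (4S)-4-benzyl-3-[(2E)-but-2-enoyl]oxazolidin-2-one (n-Bu2BOTf, Et3N, CH2Cl2, −78 °C) should add through its α-carbon to give the syn aldol adduct F2, whose vinyl-bearing carbon and carbinol have the configuration of C7 and C8. Silylation (TBSOTf, 2,6-lutidine) would give the silyl ether F3, and LiOH/H2O2 would release the carboxylic acid F4 and the auxiliary. Activation with isobutyl chloroformate and Et3N and treatment with diazomethane would give the diazoketone F5. Wolff rearrangement (PhCO2Ag, Et3N, MeOH), in which C7 migrates with retention, would insert C11 and deliver the methyl ester, rejoining at 14.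

Step 9. The borane may attack C6 as well as C3, add twice, or react too slowly with the hindered conjugated diene. The fallback uses an electrophilic oxygen source and a reductive opening, with no boron and a different selectivity profile. From 15, one equivalent of buffered mCPBA (NaHCO3, CH2Cl2, 0 °C) should epoxidise the more exposed C3=C4 bond from the α face to give the vinyl epoxide F6, and the remaining alkene is then deactivated. SmI2 (divalent samarium) in THF/MeOH at −78 °C would cleave the allylic C4–O bond and protonate at C6, giving the allylic alcohol F7 with the alkene already at C4=C5. Oxidation with Dess–Martin periodinane would rejoin the route at 19.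

Step 2. Regiocontrol or stereospecificity may be lost at the tertiary epoxide carbon: attack at the secondary carbon, or ionisation followed by hydride shift or elimination. The fallback builds the same quaternary centre by catalyst-controlled allylic substitution and does not pass through an epoxide. From 1, phosphorylation (ClP(O)(OEt)2, pyridine) would give geranyl diethyl phosphate F8. Copper-catalysed enantioselective SN2′ substitution with diisobutyl(prop-1-ynyl)aluminium (from propyne, (i-Bu)2AlH and catalytic Et3N), using CuCl2·2H2O and a chiral sulfonate-bearing imidazolinium salt of the appropriate hand, should give the 1,4-enyne F9 with the alkyne-bearing quaternary carbon in place. Hydroboration of its vinyl group with 9-BBN-H would give the primary alkylborane F10, oxidation with H2O2/NaOH the primary alcohol F11, and Dess–Martin oxidation would rejoin the route at 8.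

Step 12. The alkoxide competes for the iminium salt and the dianion may be alkylated at carbon only in part; a base that is too strong in the last stage would also move the alkene to C7=C11. The fallback removes the second acidic site. From 20, silylation (Et3SiCl, imidazole) would give the triethylsilyl ether F12. A single equivalent of LiN(iPr)2 and Eschenmoser's salt would give the Mannich base F13, MeI the ammonium iodide F14, and aq. NaHCO3 the protected acrylate F15. Selective removal of the allylic triethylsilyl group (pyridinium p-toluenesulfonate, MeOH, 0 °C), which leaves the hindered tert-butyldimethylsilyl ether at C8, would rejoin the route at 23.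

## Further compounds

F1 | step 8 | methyl 2-[(1S,4R,6R)-6-(tert-butyldimethylsilyloxy)-4-methyl-4-(4-methylpent-3-enyl)-3-(prop-1-en-2-yl)cyclohex-2-en-1-yl]acetate | COC(=O)C[C@H]1C=C(C(C)=C)[C@](C)(CCC=C(C)C)C[C@H]1O[Si](C)(C)C(C)(C)C
F2 | step 6 | (4S)-4-benzyl-3-[(2S,3R,5R)-2-ethenyl-3-hydroxy-5,9-dimethyl-5-(prop-1-ynyl)dec-8-enoyl]-1,3-oxazolidin-2-one | C=C[C@H](C(=O)N1[C@@H](Cc2ccccc2)COC1=O)[C@H](O)C[C@](C)(C#CC)CCC=C(C)C
F3 | step 6 | (4S)-4-benzyl-3-[(2S,3R,5R)-3-(tert-butyldimethylsilyloxy)-2-ethenyl-5,9-dimethyl-5-(prop-1-ynyl)dec-8-enoyl]-1,3-oxazolidin-2-one | C=C[C@H](C(=O)N1[C@@H](Cc2ccccc2)COC1=O)[C@H](O[Si](C)(C)C(C)(C)C)C[C@](C)(C#CC)CCC=C(C)C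
F4 | step 6 | (2S,3R,5R)-3-(tert-butyldimethylsilyloxy)-2-ethenyl-5,9-dimethyl-5-(prop-1-ynyl)dec-8-enoic acid | C=C[C@H](C(O)=O)[C@H](O[Si](C)(C)C(C)(C)C)C[C@](C)(C#CC)CCC=C(C)C
F5 | step 6 | (3S,4R,6R)-4-(tert-butyldimethylsilyloxy)-1-diazo-3-ethenyl-6,10-dimethyl-6-(prop-1-ynyl)undec-9-en-2-one | C=C[C@H](C(=O)C=[N+]=[N-])[C@H](O[Si](C)(C)C(C)(C)C)C[C@](C)(C#CC)CCC=C(C)C
F6 | step 9 | 3α,4α-epoxide of 15 (methyl 8β-(tert-butyldimethylsilyloxy)-3α,4α-epoxy-13-nor-eudesm-5-en-12-oate) | COC(=O)C[C@H]1C=C2[C@]3(C)O[C@@H]3CC[C@]2(C)C[C@H]1O[Si](C)(C)C(C)(C)C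
F7 | step 9 | methyl 2-[(2R,3R,4aR,7R)-3-(tert-butyldimethylsilyloxy)-7-hydroxy-4a,8-dimethyl-1,2,3,4,4a,5,6,7-octahydronaphthalen-2-yl]acetate (3α-alcohol) | COC(=O)C[C@H]1CC2=C(C)[C@H](O)CC[C@]2(C)C[C@H]1O[Si](C)(C)C(C)(C)C
F8 | step 2 | diethyl (2E)-3,7-dimethylocta-2,6-dien-1-yl phosphate | CCOP(=O)(OCC)OC/C=C(\C)CCC=C(C)C
F9 | step 2 | (3R)-3,7-dimethyl-3-(prop-1-ynyl)octa-1,6-diene | C=C[C@](C)(C#CC)CCC=C(C)C
F10 | step 2 | 9-[(3S)-3,7-dimethyl-3-(prop-1-ynyl)oct-6-enyl]-9-borabicyclo[3.3.1]nonane | CC#C[C@@](C)(CCB1C2CCCC1CCC2)CCC=C(C)C
F11 | step 2 | (3R)-3,7-dimethyl-3-(prop-1-ynyl)oct-6-en-1-ol | OCC[C@](C)(C#CC)CCC=C(C)C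
F12 | step 12 | 3-O-triethylsilyl ether of 20 | COC(=O)C[C@H]1CC2=C(C)[C@@H](O[Si](CC)(CC)CC)CC[C@]2(C)C[C@H]1O[Si](C)(C)C(C)(C)C
F13 | step 12 | 3-O-triethylsilyl ether of 21 (both C11 epimers) | COC(=O)C(CN(C)C)[C@H]1CC2=C(C)[C@@H](O[Si](CC)(CC)CC)CC[C@]2(C)C[C@H]1O[Si](C)(C)C(C)(C)C
F14 | step 12 | 3-O-triethylsilyl ether of 22 (both C11 epimers) | COC(=O)C(C[N+](C)(C)C)[C@H]1CC2=C(C)[C@@H](O[Si](CC)(CC)CC)CC[C@]2(C)C[C@H]1O[Si](C)(C)C(C)(C)C.[I-]
F15 | step 12 | 3-O-triethylsilyl ether of 23 | C=C(C(=O)OC)[C@H]1CC2=C(C)[C@@H](O[Si](CC)(CC)CC)CC[C@]2(C)C[C@H]1O[Si](C)(C)C(C)(C)C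
A1 | alternative 1 | methyl 8β-hydroxy-3β-(2-methylpropanoyloxy)eudesma-4,11(13)-dien-12-oate | C=C(C(=O)OC)[C@H]1CC2=C(C)[C@@H](OC(=O)C(C)C)CC[C@]2(C)C[C@H]1O
A2 | alternative 1 | methyl (2Z)-2-(bromomethyl)-4-[(3S,6R)-2,6-dimethyl-3-(2-methylpropanoyloxy)-6-(2-oxoethyl)cyclohex-1-en-1-yl]but-2-enoate | COC(=O)/C(CBr)=C/CC1=C(C)[C@@H](OC(=O)C(C)C)CC[C@]1(C)CC=O
A3 | alternative 2 | (4aR,8aS)-6-(tert-butyldimethylsilyloxy)-2-methoxy-4a-methyl-4a,5,8,8a-tetrahydronaphthalene-1,4-dione | COC1=CC(=O)[C@]2(C)CC(O[Si](C)(C)C(C)(C)C)=CC[C@@H]2C1=O
A4 | alternative 2 | 2-methoxy-5-methylcyclohexa-2,5-diene-1,4-dione | COC1=CC(=O)C(C)=CC1=O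
A5 | alternative 2 | tert-butyl(buta-1,3-dien-2-yloxy)dimethylsilane | C=CC(=C)O[Si](C)(C)C(C)(C)C
A6 | alternative 3 | methyl 2-[(2R,3R,4aS)-3-(tert-butyldimethylsilyloxy)-4a,8-dimethyl-1,2,3,4,4a,7-hexahydronaphthalen-2-yl]acetate | COC(=O)C[C@H]1CC2=C(C)CC=C[C@]2(C)C[C@H]1O[Si](C)(C)C(C)(C)C
A7 | alternative 3 | methyl (3R,4R,6E)-3-(but-2-ynyl)-4-(tert-butyldimethylsilyloxy)-6-methylnona-6,8-dienoate | COC(=O)C[C@@H](CC#CC)[C@H](O[Si](C)(C)C(C)(C)C)C/C(C)=C/C=C
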